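| flask | starting material | reagent in the second phase | remark | time | volume of the second phase over the first |
|---|---|---|---|---|---|
| gamma | 0.080 M | 0.32 M | run made earlier |  |  |
| epsilon | 0.32 M | 0.32 M | run made earlier |  |  |
| delta | 0.16 M | 0.64 M | run made earlier |  |  |
| flask | 0.16 M | 0.320 M |  | 20 min | 0.50 |

| run | time / min | target / % | starting material / % |
|---|---|---|---|
| gamma | 1.00 | 19.5 | 54.2 |
| gamma | 1.33 | 20.4 | 44.8 |
| gamma | 2.00 | 18.2 | 31.2 |
| gamma | 3.00 | 14.6 | 18.5 |
| gamma | 5.00 | 8.8 | 8.7 |
| gamma | 8.00 | 3.6 | 3.3 |
| gamma | 12.0 | 1.5 | 0.5 |
| epsilon | 1.00 | 18.2 | 62.1 |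
| epsilon | 1.33 | 19.9 | 55.6 |
| epsilon | 2.00 | 19.9 | 48.3 |
| epsilon | 3.00 | 19.9 | 42.5 |
| epsilon | 5.00 | 19.7 | 38.3 |
| epsilon | 8.00 | 20.2 | 38.0 |
| epsilon | 12.0 | 19.6 | 37.6 |
| delta | 1.00 | 18.7 | 31.8 |
| delta | 3.00 | 6.4 | 5.4 |
| delta | 6.00 | 1.4 | 0.6 |
| delta | 8.00 | 0.7 | 0.9 |
| delta | 12.0 | 0.1 | 0.5 |

(scatter of a reading: 0.3 percentage points)

- target at 20 min, in percent of the starting material charged
- part of the starting material charged that has reacted at 20 min

- in the second phase: reagent in the second phase; everything else is in the first
- charges count per volume of the first phase; a concentration in a rate is the amount of a species over the volume of its own phase; every rate counts per litre of the first phase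
- the earlier runs were read with a standard deviation of 0.3 percentage points
- the earlier runs hold the two phases in the same ratio of volumes as the flask asked about

1. A flask cannot spend more reagent than was charged. The epsilon run stands still at 37.6% starting material and 19.6% target. If each reacted starting material costs one reagent and each that went on past target costs a second, that is 1.05 equivalents against 1.00 charged, so reagent is the limiting reagent there.

2. This flask has the cover N = c(reagent in the second phase) / (2 c(starting material)) = 1.00, the reagent charged over what a double passage of the starting material costs.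

3. Epsilon, at N = 0.500, stalls. Gamma and delta, at 2.00 and 2.00, fall to 0.5% and 0.5% starting material. This flask, at N = 1.00, lies on the border, so reagent, starting material and target should fade together.

4. N gives the end, not the pace. Gamma's first minute reads k = 0.0319 M⁻¹ s⁻¹. Its later readings show target close to starting material (8.8%, 8.7%), so we take them equal. In this flask, at N = 1.00, reagent left is then 3 s c(starting material), with s the share of starting material left. This second-order tail gives s = 5.44% at 20 min, so we expect 94.6% reacted and about 5.44% target.

5. The forecast, "giving a slow second-order tail", says 6% target and 94.9% reacted.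

6. The flask gives 7.89% target and 92.6% reacted.

    target ⇌ isomer of the product (K = 0.470, k = 0.0310 s⁻¹)
    reagent in the reaction phase + target → over-reacted product (k = 0.00780 M⁻¹ s⁻¹)
    reagent in the reaction phase → decomposed reagent (k = 6.50 × 10⁻⁴ s⁻¹)
    starting material + reagent in the reaction phase → target (k = 0.0480 M⁻¹ s⁻¹)
    reagent in the reaction phase ⇌ reagent in the second phase, rate k5*([reagent in the reaction phase] - [reagent in the second phase]/K5) per volume of the first phase (partition coefficient = 0.380, kL = 0.0230 s⁻¹)
    reagent in the reaction phase + target → over-reaction product (k = 0.0930 M⁻¹ s⁻¹)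

With the path from reagent in the reaction phase + target to over-reaction product struck out, this flask holds 44.1% target instead of 7.89%; that path is the largest single effect, though not the whole. The border shows in this flask: at 0.284 M reagent, N falls from 1.00 to 0.888, and the reacted share has moved 5 points. The neighbour with 0.64 M starting material has N = 0.250, so scaling epsilon's conversion suggests a stall near 31.2% reacted. That flask gives 37.5% reacted and 17.6% target.

The earlier runs and the new flask were computed with made-up constants; scatter was added.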